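## Structural features

The target is a 3,4-dihydrocoumarin: benzene ring A (C4a, C5–C8, C8a) fused to the lactone ring B (O1, C2, C3, C4). It carries a 4-hydroxyphenyl ring (double-primed atoms) on C4 and a 4-methoxy-2-pyrone (primed atoms O1'–C6') joined through C6' to C6. Ring A is substituted at five carbons (C4a alkyl, C5 methyl, C6 pyrone, C7 hydroxyl, C8a lactone oxygen) and C8 is its only CH. The C6–C6' bond therefore lies between a methyl group and an oxygen substituent, and the two resorcinol oxygens O7 and O1 have different fates. C4 (R) is the only stereocentre, doubly benzylic and peri to the C5 methyl group; no stereocentre adjoins it, so it must be set by absolute control. Fragile groups are the aryl lactone (opened by base and nucleophiles), the methoxypyrone (a vinylogous ester, sensitive to hydroxide and strong Lewis acids) and the electron-rich ring A with its phenols (oxidation, electrophiles at C8). The real difficulties are the hindered C6–C6' bond, the choice between C4a and C8 (and between O1 and O7) when ring B is closed, and enantiocontrol at C4. The key step uses the fact that C5'–C6' together with C6 is an aryl alkyne in disguise, while O1', C2', C3' and C4' with its methoxy group are an intact 3-methoxyacrylic acid. The pyrone can thus be closed across the alkyne (C4'–C5' and O1'–C6') with the C6–C6' bond already in place.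

## Logic of the disconnections

**12 to 11.** The O–CH2Ph bonds at O7 and O4'' are cut. Both phenols have to be masked during the base- and oxidant-mediated ring closure, and benzyl ethers leave under neutral conditions that spare the lactone. The last step becomes one operation. The demand is that hydrogenolysis must not touch the pyrone double bonds.

**11 to 8 and 10.** C4–C4a and O1–C2 are cut. One catalytic event then forms ring B and the stereocentre, and the target falls into two pieces of similar size. The demand is that carbon attack occurs at C4a and not at C8, and from one face. For that reason 8 has only O8a free: C4a is then ortho to the phenoxide and para to the ether oxygen, C8 lies between two oxygen substituents, and O7 cannot lactonise. Face selectivity has to come from the chiral carbene.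

**8 to 7.** The O8a–CH2OMe bond is cut. An acetal on O8a and a benzyl ether on O7 are orthogonal, which is what makes the previous disconnection regiochemically safe. Nothing is gained in skeleton. The demand is an acid treatment that leaves the 4'-methoxy group alone, hence methanol as solvent so that any exchange is degenerate.

**10 to 9.** The O4''–CH2Ph bond is cut. A free para-phenoxide would deactivate the acyl azolium and would itself be acylated. The forward step is a plain O-alkylation.

**7 to 4 and 6.** C4'–C5' and O1'–C6' are cut. No bond has to be made at the di-ortho-substituted C6, and the 4'-methoxy group arrives with 6. The aryl pyrone is reduced to an aryl alkyne and a four-carbon acid. The demands are cleavage of the β-C–H of 6, insertion of 4 with its aryl-bearing carbon next to oxygen, and an anode that spares ring A.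

**4 to 3.** The terminal carbon C5' is removed, leaving C6' as a formyl carbon. The hindered C6–C6' bond is thereby traced to the aryl–CHO bond of a benzaldehyde. The demand is a one-carbon homologation that works on an electron-rich, di-ortho-substituted aldehyde and tolerates both ethers.

**3 to 2 to 1.** O7–CH2Ph is cut first, then O8a–CH2OMe. In 1 the hydroxyl para to the formyl group is free and more acidic, while the ortho hydroxyl is hydrogen-bonded. The acetal can therefore be placed selectively on the future O8a and the benzyl group on the future O7. This buys the O1/O7 differentiation for one extra alkylation. The demand is mono-selectivity in the first alkylation.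

**6 to 5.** The acyl–OMe bond is cut, because the ester is the stable commercial form. The demand is a work-up that does not hydrolyse the enol ether.

## Other disconnections considered

**Alternative 1:** The cut runs through ring A at C4a–C5 and C6–C7. The ring is assembled from the dioxygenated cyclohexadiene A2 (which supplies C4a, C8a, C8, C7 and a saturated two-carbon bridge) and the alkynylpyrone A3 (which supplies C5 and C6). Forward, a Diels–Alder addition would be followed by loss of the bridge as an alkene in a retro-Diels–Alder step (Alder–Rickert), giving A1.
- In favour: every substituent of ring A is placed by construction, O7 and O8a emerge differently protected, and the C4 side chain sits on C4a from the start. On ring A regiochemistry this alternative is better than the chosen plan, which must win C4a over C8 in step 8. It is the equal of the chosen plan in avoiding a cross-coupling at C6, and it needs no electrolysis.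
- Against: the diene terminus that becomes C4a is fully substituted and carries the branched stereogenic chain. A3 is only weakly activated, and its 2-pyrone is itself a diene and a dienophile. Forcing thermal conditions would be needed, under which silyl enol ethers can migrate. A2 requires two different enol ethers to be formed regioselectively from an unsymmetrical 1,3-dione, with the stereocentre already installed by a separate asymmetric step.
- Comparison: the mechanism is a thermal pericyclic cascade against a catalytic C–H annulation. With the synthesis of A2 and A3 and three operations after A1 (desilylation with lactonisation, two deprotections), the step count would be clearly higher than nine.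

**Alternative 2:** The cut is again in ring A (C6–C7 and C5–C6), but both halves come from one pyrone, A5. Forward, a hindered lithium amide would deprotonate the 6-methyl group of one molecule of A5, and the anion would attack the lactone carbonyl of a second. The opened chain would reclose by aldol condensation onto its methyl ketone and aromatise to A4.
- In favour: a single metal-free step of a known carbanion type creates ring A and the hindered C6–C6' bond from one simple building block. On precedent and on steps to the aryl-pyrone stage it is better than the chosen plan, which needs five steps to reach 7.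
- Against: A4 has O7 free and O8a benzylated, the reverse of what a phenol-directed closure of ring B needs, and its 4'-oxygen is benzylated rather than methylated. Protection of O7, double debenzylation and selective methylation of the acidic 4'-hydroxyl would use up the steps saved. The self-condensation also has to stop at the dimer although A4 is more acidic than A5.
- Comparison: for everything after the aryl pyrone (C4a against C8, the C4 stereocentre) this alternative is only the equal of the chosen plan. Its total length would be similar or slightly greater.

**Alternative 3:** The cut is in the 4-hydroxyphenyl ring at C1''–C6'' and C2''–C3''. Forward, the aldehyde arm of A7 would be activated as an enamine under secondary-amine/carboxylic-acid catalysis and would add to the ynone A8. The methyl ketone would then condense onto the former aldehyde carbon, and the cyclohexadienone would tautomerise to the phenol A6.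
- In favour: the stereocentre would come from an enantioselective opening of a symmetrical anhydride, a well-established kind of control that may be the equal of the carbene step in reliability. Ring A is regiochemically fixed from the outset (side chain on C4a, bromine marking C6); on that point this alternative is better than the chosen plan.
- Against: a benzene ring that can be bought ready-made is built atom by atom, and A8 is prone to polymerise under amine catalysis. Above all, the pyrone must afterwards be attached at C6 by cross-coupling at a bromide flanked by a methyl group and a MOM ether. That is the one bond the chosen plan never has to make; on this point the alternative is worse.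
- Comparison: with the anhydride synthesis, half-ester reduction, ring construction, cross-coupling and closure of ring B, the sequence would be well beyond nine steps.

Key step: step 5

Assumption: the (5aR,10bS) aminoindanol-derived N-mesityl triazolium salt is taken to direct the arene to the Re face of C-β of the acyl azolium, which gives (4R); if the sense proves opposite, the (5aS,10bR) antipode is used with no other change.

## Route

Step 1
Reactants: 1 2,4-dihydroxy-6-methylbenzaldehyde
Product: 2 2-hydroxy-4-(methoxymethoxy)-6-methylbenzaldehyde
Conditions: MOMCl (1.05 equiv), K2CO3, acetone, 0 °C to rt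
Reagents that add atoms: chloromethyl methyl ether, COCCl
Why: Williamson-type O-alkylation; the hydroxyl para to the formyl group is the more acidic and is not held in the hydrogen bond to the carbonyl oxygen, so one equivalent of MOMCl with a weak base should alkylate it alone.

Step 2
Reactants: 2 2-hydroxy-4-(methoxymethoxy)-6-methylbenzaldehyde
Product: 3 2-(benzyloxy)-4-(methoxymethoxy)-6-methylbenzaldehyde
Conditions: BnBr, K2CO3, DMF, 60 °C
Reagents that add atoms: benzyl bromide, BrCc1ccccc1
Why: Williamson ether synthesis on the remaining hydrogen-bonded phenol, which needs the more forcing conditions; the benzyl group goes on the oxygen that becomes O7 and survives the later acidic removal of the MOM group.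

Step 3
Reactants: 3 2-(benzyloxy)-4-(methoxymethoxy)-6-methylbenzaldehyde
Product: 4 1-(benzyloxy)-2-ethynyl-5-(methoxymethoxy)-3-methylbenzene
Conditions: dimethyl (1-diazo-2-oxopropyl)phosphonate (1.5 equiv), K2CO3, MeOH, 0 °C to rt
Reagents that add atoms: dimethyl (1-diazo-2-oxopropyl)phosphonate, COP(=O)(OC)C(=[N+]=[N-])C(C)=O
Why: Ohira–Bestmann (Seyferth–Gilbert) homologation: methanolysis of the reagent frees the diazomethylphosphonate anion, which olefinates the aldehyde, and the diazoalkene loses N2 with a 1,2-shift to give the terminal alkyne; both ethers are inert to K2CO3/MeOH and the aldehyde has no α-hydrogen.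

Step 4
Reactants: 5 methyl (E)-3-methoxyacrylate
Product: 6 (E)-3-methoxyacrylic acid
Conditions: LiOH·H2O (1.5 equiv), THF/H2O, 0 °C to rt; then 1 M HCl to pH 3, 0 °C
Reagents that add atoms: lithium hydroxide, [Li+].[OH-]
Why: Saponification of a methyl ester by acyl–oxygen cleavage; the enol ether and its E geometry are stable to hydroxide, and brief cold acidification avoids hydrolysis of the enol ether.

Step 5
Reactants: 4 1-(benzyloxy)-2-ethynyl-5-(methoxymethoxy)-3-methylbenzene; 6 (E)-3-methoxyacrylic acid
Product: 7 6-[2-(benzyloxy)-4-(methoxymethoxy)-6-methylphenyl]-4-methoxy-2H-pyran-2-one
Conditions: 6 (2 equiv), [Cp*IrCl2]2 (5 mol %), KOAc (2 equiv), MeOH, 60 °C, undivided cell, graphite-felt anode, Pt cathode, constant current (2 mA), 4 added slowly by syringe pump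
Reagents that add atoms: none
Why: Proposed new method: the closest known reaction type is the electro-oxidative [Cp*IrCl2]2-catalysed C–H/O–H annulation of acrylic acids with internal alkynes to 2-pyrones, which has not been shown with a terminal aryl alkyne or a 3-alkoxyacrylic acid. Acetate-assisted metalation of 6 at C4' is expected because in the E acid the only hydrogen cis to the carboxylate is the one on the methoxy-bearing carbon, the same hydrogen that chelation-directed lithiation of 3-alkoxyacrylates removes, and it gives a five-membered iridacycle of trivalent iridium. Alkyne 4 should then insert with its unsubstituted carbon forming C4'–C5' and its aryl-bearing carbon on iridium, the usual sense for terminal alkynes in carboxylate-assisted annulations of this catalyst type, since the C–C bond forms at the less hindered terminus and the aryl group stabilises the metal–carbon bond. C–O reductive elimination from the seven-membered iridacycle closes the pyrone ring (O1'–C6', a formal oxidative [4+2] annulation) and leaves a monovalent iridium η4-pyrone complex, which the anode oxidises back to trivalent iridium while the cathode reduces protons to H2, so no chemical oxidant is present. No stereocentre is formed. The step needs regioselective insertion, which the steric difference between hydrogen and a di-ortho-substituted aryl group should secure, and chemoselectivity against alkyne self-coupling and anodic oxidation of ring A, which slow addition of 4, an excess of 6 and a low current density at a large-area anode are meant to secure because the iridium intermediate should be oxidised at a lower potential than a dialkoxyarene. The hindered C6–C6' bond is already present in 4 as the aryl–alkyne bond, so no cross-coupling at the di-ortho-substituted carbon is required.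

Step 6
Reactants: 7 6-[2-(benzyloxy)-4-(methoxymethoxy)-6-methylphenyl]-4-methoxy-2H-pyran-2-one
Product: 8 6-[2-(benzyloxy)-4-hydroxy-6-methylphenyl]-4-methoxy-2H-pyran-2-one
Conditions: HCl (from AcCl), MeOH, 0 to 40 °C
Reagents that add atoms: none
Why: Acid-catalysed acetal exchange transfers the MOM group to methanol as dimethoxymethane, which keeps formaldehyde equivalents away from the electron-rich ring; the benzyl ether is stable, and any exchange at C4' in methanol returns the same methoxy group.

Step 7
Reactants: 9 (E)-4-hydroxycinnamaldehyde
Product: 10 (E)-3-[4-(benzyloxy)phenyl]prop-2-enal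
Conditions: BnBr, K2CO3, acetone, 50 °C
Reagents that add atoms: benzyl bromide, BrCc1ccccc1
Why: Williamson ether synthesis on the phenoxide; masking this phenol prevents a para-oxido group from deactivating the acyl azolium or being acylated in step 8, and the same hydrogenolysis removes it at the end.

Step 8
Reactants: 8 6-[2-(benzyloxy)-4-hydroxy-6-methylphenyl]-4-methoxy-2H-pyran-2-one; 10 (E)-3-[4-(benzyloxy)phenyl]prop-2-enal
Product: 11 (4R)-7-(benzyloxy)-4-[4-(benzyloxy)phenyl]-6-(4-methoxy-2-oxo-2H-pyran-6-yl)-5-methyl-3,4-dihydro-2H-chromen-2-one
Conditions: 10 (1.5 equiv), (5aR,10bS)-N-mesityl indeno-oxazino-triazolium chloride (15 mol %), K2CO3 (0.5 equiv), 3,3',5,5'-tetra-tert-butyldiphenoquinone (1.2 equiv), 4 Å MS, toluene, rt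
Reagents that add atoms: none
Why: Oxidative NHC catalysis, the [3+3] annulation of an α,β-unsaturated acyl azolium with a hydroxyarene known for naphthols and electron-rich phenols: the Breslow intermediate of 10 is oxidised by the diphenoquinone, the phenoxide of 8 adds through C4a to C-β (directly or by O-addition and [3,3] shift), and the C8a oxygen then acylates to close ring B and release the carbene. C4a is the only ring carbon ortho to the free phenoxide and para to the benzyloxy group, whereas C8 lies between two oxygen substituents and O7 cannot lactonise, so a single constitution is expected. The fused chiral backbone of the carbene blocks one face of the acyl azolium so that the arene adds to the Re face of C-β, which sets (4R).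

Step 9
Reactants: 11 (4R)-7-(benzyloxy)-4-[4-(benzyloxy)phenyl]-6-(4-methoxy-2-oxo-2H-pyran-6-yl)-5-methyl-3,4-dihydro-2H-chromen-2-one
Product: 12 (4R)-7-hydroxy-4-(4-hydroxyphenyl)-6-(4-methoxy-2-oxo-2H-pyran-6-yl)-5-methyl-3,4-dihydro-2H-chromen-2-one
Conditions: H2 (1 atm), Pd/C (10 wt %), EtOAc, rt, stopped at full debenzylation
Reagents that add atoms: none
Why: Catalytic hydrogenolysis of two aryl benzyl ethers under neutral conditions; the aryl lactone, the C4 stereocentre (a C–H with no benzylic C–O bond) and the trisubstituted, heteroatom-bearing pyrone double bonds should be untouched at 1 atm and room temperature.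

## Compound list

1 | 2,4-dihydroxy-6-methylbenzaldehyde | Cc1cc(O)cc(O)c1C=O | starting material
2 | 2-hydroxy-4-(methoxymethoxy)-6-methylbenzaldehyde | COCOc1cc(C)c(C=O)c(O)c1 | intermediate
3 | 2-(benzyloxy)-4-(methoxymethoxy)-6-methylbenzaldehyde | COCOc1cc(C)c(C=O)c(OCc2ccccc2)c1 | intermediate
4 | 1-(benzyloxy)-2-ethynyl-5-(methoxymethoxy)-3-methylbenzene | COCOc1cc(C)c(C#C)c(OCc2ccccc2)c1 | intermediate
5 | methyl (E)-3-methoxyacrylate | CO/C=C/C(=O)OC | starting material
6 | (E)-3-methoxyacrylic acid | CO/C=C/C(=O)O | intermediate
7 | 6-[2-(benzyloxy)-4-(methoxymethoxy)-6-methylphenyl]-4-methoxy-2H-pyran-2-one | COCOc1cc(C)c(-c2cc(OC)cc(=O)o2)c(OCc2ccccc2)c1 | intermediate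
8 | 6-[2-(benzyloxy)-4-hydroxy-6-methylphenyl]-4-methoxy-2H-pyran-2-one | COc1cc(-c2c(C)cc(O)cc2OCc2ccccc2)oc(=O)c1 | intermediate
9 | (E)-4-hydroxycinnamaldehyde | O=C/C=C/c1ccc(O)cc1 | starting material
10 | (E)-3-[4-(benzyloxy)phenyl]prop-2-enal | O=C/C=C/c1ccc(OCc2ccccc2)cc1 | intermediate
11 | (4R)-7-(benzyloxy)-4-[4-(benzyloxy)phenyl]-6-(4-methoxy-2-oxo-2H-pyran-6-yl)-5-methyl-3,4-dihydro-2H-chromen-2-one | COc1cc(-c2c(OCc3ccccc3)cc3c(c2C)[C@@H](c2ccc(OCc4ccccc4)cc2)CC(=O)O3)oc(=O)c1 | intermediate
12 | (4R)-7-hydroxy-4-(4-hydroxyphenyl)-6-(4-methoxy-2-oxo-2H-pyran-6-yl)-5-methyl-3,4-dihydro-2H-chromen-2-one | COc1cc(-c2c(O)cc3c(c2C)[C@@H](c2ccc(O)cc2)CC(=O)O3)oc(=O)c1 | target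

## Step count and least certain steps

Total step count: 9. Longest linear sequence: 7 steps (1, 2, 3, 5, 6, 8, 9); steps 4 and 7 are side branches.

**Step 5 (key step, proposed new method).** The most likely failure is consumption of the terminal alkyne before productive insertion, by metal acetylide formation and self-coupling or by addition of the carboxylate across the triple bond. A terminal C–H and a free acid are both reactive towards the catalyst, and the di-ortho-substituted aryl group slows insertion. Oxidation of ring A at the anode is the second risk.
Fallback (known chemistry), from 3 back to 7: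
- The dianion of methyl acetoacetate (NaH, then n-BuLi, THF, −78 °C) is added to 3 to give methyl 5-[2-(benzyloxy)-4-(methoxymethoxy)-6-methylphenyl]-5-hydroxy-3-oxopentanoate F1.
- The benzylic alcohol is oxidised with Dess–Martin periodinane in CH2Cl2 to methyl 5-[2-(benzyloxy)-4-(methoxymethoxy)-6-methylphenyl]-3,5-dioxopentanoate F2.
- DBU in hot toluene closes F2 to 6-[2-(benzyloxy)-4-(methoxymethoxy)-6-methylphenyl]-4-hydroxy-2H-pyran-2-one F3.
- Me2SO4 and K2CO3 in acetone methylate the 4-hydroxyl to give 7.

**Step 8.** The most likely failures are acylation of the phenol oxygen without C–C bond formation, slow attack at the methyl-flanked C4a, and poor facial selectivity. The phenol is less nucleophilic than a naphthol, and the C5 methyl group crowds the reacting carbon.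
Fallback, from 8 back to 11:
- Pd(OAc)2-catalysed hydroarylation of ethyl propiolate in TFA/CH2Cl2 is an electrophilic metalation para to the benzyloxy group followed by lactonisation. It should give 7-(benzyloxy)-6-(4-methoxy-2-oxo-2H-pyran-6-yl)-5-methyl-2H-chromen-2-one F4.
- Asymmetric 1,4-addition of 4-(benzyloxy)phenylboronic acid to F4 (Hayashi–Miyaura reaction, Rh(acac)(C2H4)2 with the Segphos enantiomer that delivers the aryl group to the face giving 4R, dioxane/H2O, 60 °C; a monovalent rhodium aryl adds to the coumarin) then gives 11.

**Step 9.** The most likely failure is partial hydrogenation of the pyrone ring while the hindered O7 benzyl ether is still being cleaved, because the two reductions can overlap in rate.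
Fallback, from 11 directly to 12: non-reductive cleavage of both benzyl ethers with BCl3 and pentamethylbenzene as cation scavenger in CH2Cl2 at −78 °C. This is a Lewis-acid mechanism that cannot reduce the pyrone, and it makes no new compound (F0).

**Step 3.** The most likely failure is incomplete conversion, since the aldehyde is electron-rich and flanked by two ortho substituents and the diazophosphonate anion decomposes in methanol while it waits.
Fallback, from 3 back to 4: Corey–Fuchs sequence. CBr4/PPh3 in CH2Cl2 gives 1-(benzyloxy)-2-(2,2-dibromoethenyl)-5-(methoxymethoxy)-3-methylbenzene F5. n-BuLi (2.2 equiv, THF, −78 °C) followed by an aqueous quench then gives 4 through the Fritsch–Buttenberg–Wiechell rearrangement.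

## Further compounds

F1 | step 5 | methyl 5-[2-(benzyloxy)-4-(methoxymethoxy)-6-methylphenyl]-5-hydroxy-3-oxopentanoate (racemic) | COC(=O)CC(=O)CC(O)c1c(C)cc(OCOC)cc1OCc1ccccc1
F2 | step 5 | methyl 5-[2-(benzyloxy)-4-(methoxymethoxy)-6-methylphenyl]-3,5-dioxopentanoate | COC(=O)CC(=O)CC(=O)c1c(C)cc(OCOC)cc1OCc1ccccc1
F3 | step 5 | 6-[2-(benzyloxy)-4-(methoxymethoxy)-6-methylphenyl]-4-hydroxy-2H-pyran-2-one | COCOc1cc(C)c(-c2cc(O)cc(=O)o2)c(OCc2ccccc2)c1
F4 | step 8 | 7-(benzyloxy)-6-(4-methoxy-2-oxo-2H-pyran-6-yl)-5-methyl-2H-chromen-2-one | COc1cc(-c2c(OCc3ccccc3)cc3oc(=O)ccc3c2C)oc(=O)c1
F0 | step 9 | none | none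
F5 | step 3 | 1-(benzyloxy)-2-(2,2-dibromoethenyl)-5-(methoxymethoxy)-3-methylbenzene | COCOc1cc(C)c(C=C(Br)Br)c(OCc2ccccc2)c1
A1 | alternative 1 | methyl (3R)-3-[6-(tert-butyldimethylsilyloxy)-4-(methoxymethoxy)-3-(4-methoxy-2-oxo-2H-pyran-6-yl)-2-methylphenyl]-3-[4-(tert-butyldimethylsilyloxy)phenyl]propanoate | COCOc1cc(O[Si](C)(C)C(C)(C)C)c([C@@H](c2ccc(O[Si](C)(C)C(C)(C)C)cc2)CC(=O)OC)c(C)c1-c1cc(OC)cc(=O)o1
A2 | alternative 1 | methyl (3R)-3-[2-(tert-butyldimethylsilyloxy)-4-(methoxymethoxy)cyclohexa-1,3-dien-1-yl]-3-[4-(tert-butyldimethylsilyloxy)phenyl]propanoate | COCOC1=CC(O[Si](C)(C)C(C)(C)C)=C([C@@H](c2ccc(O[Si](C)(C)C(C)(C)C)cc2)CC(=O)OC)CC1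
A3 | alternative 1 | 4-methoxy-6-(prop-1-yn-1-yl)-2H-pyran-2-one | CC#Cc1cc(OC)cc(=O)o1
A4 | alternative 2 | 4-(benzyloxy)-6-[4-(benzyloxy)-2-hydroxy-6-methylphenyl]-2H-pyran-2-one | O=c1cc(OCc2ccccc2)cc(-c2c(C)cc(OCc3ccccc3)cc2O)o1
A5 | alternative 2 | 4-(benzyloxy)-6-methyl-2H-pyran-2-one | Cc1cc(OCc2ccccc2)cc(=O)o1
A6 | alternative 3 | methyl (3R)-3-[3-bromo-4,6-bis(methoxymethoxy)-2-methylphenyl]-3-(4-hydroxyphenyl)propanoate | COCOc1cc(OCOC)c(Br)c(C)c1[C@@H](c1ccc(O)cc1)CC(=O)OC
A7 | alternative 3 | methyl (3S)-3-[3-bromo-4,6-bis(methoxymethoxy)-2-methylphenyl]-5-oxopentanoate | COCOc1cc(OCOC)c(Br)c(C)c1[C@@H](CC=O)CC(=O)OC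
A8 | alternative 3 | but-3-yn-2-one | CC(=O)C#C
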